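The cyclohexenone ring (C1 quaternary carbinol, C2 ketone, C3=C4 alkene, C5 benzoate carbon, C6 carbinol) is cut at C2–C3 and C5–C6 into two three-carbon pieces. A [3+3] ylide annulation joins allylidenetriphenylphosphorane (C3–C5) to a formyl acyl chloride (C6–C1–C2): γ-acylation forges C2–C3 and intramolecular Wittig olefination forges C5=C6, giving a silylated ortho-quinol dienone. It exploits the 1,3-placement of the C2 ketone and C6 carbinol across quaternary C1 and the vinylogous C2(=O)–C3=C4–C5 array. C1 is set by catalytic desymmetrisation; C6 and C5 follow by face-selective epoxidation and anti opening with benzoate.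

Key step: step 6

Assumption: the sense of the copper-catalysed desymmetrisation in step 2 follows the ligand enantiomer; the hand of Ph-BOX that delivers the (S)-monobenzoate is chosen by trial.

Step 1
Reactants: 1 2,2-dimethyl-1,3-dioxan-5-one; 2 vinylmagnesium bromide
Product: 4 2-ethenylpropane-1,2,3-triol, via acetonide alcohol 3 (not isolated)
Conditions: THF, −78 to 0 °C; then 1 M HCl, MeOH, rt
Reagents that add atoms: none
Why: Grignard 1,2-addition to the symmetrical ketone followed by acid-catalysed acetonide hydrolysis should give the prochiral triol, with no stereocentre formed.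

Step 2
Reactants: 4 2-ethenylpropane-1,2,3-triol
Product: 5 (2S)-2-hydroxy-2-(hydroxymethyl)but-3-en-1-yl benzoate
Conditions: BzCl (1.0 equiv), Et3N, CuCl2 (5 mol %), Ph-BOX (5 mol %, the enantiomer that gives 5), THF, rt
Reagents that add atoms: benzoyl chloride, O=C(Cl)c1ccccc1
Why: Copper–bis(oxazoline)-catalysed desymmetrising monobenzoylation of a 2-substituted glycerol should acylate one enantiotopic hydroxymethyl group of the copper-bound 1,2-diol and so set C1 under ligand control.

Step 3
Reactants: 5 (2S)-2-hydroxy-2-(hydroxymethyl)but-3-en-1-yl benzoate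
Product: 6 (2R)-2-[(benzoyloxy)methyl]-2-hydroxybut-3-enoic acid
Conditions: TEMPO (cat.), NaOCl (cat.), NaClO2, MeCN, NaH2PO4/Na2HPO4 buffer (pH 6.7), 35 °C
Reagents that add atoms: sodium chlorite, [Na+].[O-]Cl=O
Why: TEMPO/chlorite oxidation should take the primary alcohol to the acid at near-neutral pH without touching the tertiary alcohol, the vinyl group or the benzoate, and it removes the hydroxymethyl group through which benzoyl migration could racemise C1.

Step 4
Reactants: 6 (2R)-2-[(benzoyloxy)methyl]-2-hydroxybut-3-enoic acid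
Product: 8 (2R)-2-(chlorocarbonyl)-2-[(triethylsilyl)oxy]but-3-en-1-yl benzoate, via bis(triethylsilyl) derivative 7 (not isolated)
Conditions: Et3SiOTf (2.4 equiv), 2,6-lutidine, CH2Cl2, −78 to 0 °C; then (COCl)2, DMF (cat.), 0 °C to rt; pentane, filter, evaporate
Reagents that add atoms: triethylsilyl trifluoromethanesulfonate, CC[Si](CC)(CC)OS(=O)(=O)C(F)(F)F; oxalyl chloride, O=C(Cl)C(=O)Cl
Why: The silyl triflate should silylate both the hindered tertiary alcohol and the acid, and oxalyl chloride with catalytic DMF converts a silyl ester directly into the acyl chloride under neutral conditions, so the acyl chloride never meets a free hydroxyl.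

Step 5
Reactants: 8 (2R)-2-(chlorocarbonyl)-2-[(triethylsilyl)oxy]but-3-en-1-yl benzoate
Product: 9 (2S)-3-chloro-2-formyl-3-oxo-2-[(triethylsilyl)oxy]propyl benzoate
Conditions: O3, CH2Cl2, −78 °C; then PPh3 (1.0 equiv), −78 °C to rt; evaporate, use crude
Reagents that add atoms: ozone, [O-][O+]=O
Why: Ozonolysis should cleave only the vinyl group (acyl chloride, silyl ether and the deactivated benzoate ring are inert to ozone), and anhydrous phosphine reduction of the ozonide unveils the aldehyde at the acyl chloride stage, avoiding a decarboxylation-prone β-formyl acid.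

Step 6
Reactants: 9 (2S)-3-chloro-2-formyl-3-oxo-2-[(triethylsilyl)oxy]propyl benzoate; 10 allyltriphenylphosphonium bromide
Product: 13 [(1R)-2-oxo-1-[(triethylsilyl)oxy]cyclohexa-3,5-dien-1-yl]methyl benzoate, via allylidenetriphenylphosphorane 11 (not isolated), via acyl ylide aldehyde 12 (not isolated)
Conditions: 10 (2.1 equiv), NaN(SiMe3)2 (2.0 equiv), THF, −78 to 0 °C; add slowly to 9, THF, −78 °C; then rt to 50 °C
Reagents that add atoms: none
Why: Proposed new method: the γ-carbon of allylic ylide 11 should be acylated by the acyl chloride of 9 (forming C2–C3), a second equivalent of 11 deprotonates the resulting 4-oxoalk-2-enylphosphonium salt to the vinylogous acyl ylide 12, and on warming the ylide carbon olefinates the neighbouring aldehyde intramolecularly (forming C5=C6 with loss of Ph3PO). The closest known reaction types are the γ-acylation of allylidenetriphenylphosphorane by acyl chlorides and the [3+3] annulation of the same ylide with enones (γ-attack, then intramolecular Wittig). The six-membered ring closes by 6-exo-trig attack of the ylide carbon on the formyl group; although four ring atoms are sp2, the phosphonium centre still stabilises the carbanion when C5 twists out of conjugation, and C3=C4 can reach the Z geometry through the phosphonium dienolate resonance form. No stereocentre is created, and C1, being quaternary and non-enolisable, cannot epimerise. The step needs acylation to outrun Wittig olefination of the free aldehyde and γ- rather than α-acylation: the acyl chloride is the faster electrophile at −78 °C, the aldehyde is neopentylic and shielded by the silyl ether, inverse addition keeps the ylide deficient, and α-acylation would place the hindered acyl group on the phosphorus-bearing carbon.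

Step 7
Reactants: 13 [(1R)-2-oxo-1-[(triethylsilyl)oxy]cyclohexa-3,5-dien-1-yl]methyl benzoate
Product: 14 [(1S,2S,6S)-3-oxo-2-[(triethylsilyl)oxy]-7-oxabicyclo[4.1.0]hept-4-en-2-yl]methyl benzoate
Conditions: dimethyldioxirane (acetone solution), CH2Cl2, 0 °C
Reagents that add atoms: dimethyldioxirane, CC1(C)OO1
Why: Electrophilic epoxidation should take the more electron-rich γ,δ-alkene (C5=C6) of the dienone, and attack syn to the C1 oxygen and anti to the bulkier CH2OBz group (the facial preference known for cycloadditions to 6-oxy-6-alkylcyclohexa-2,4-dienones) places the epoxide on the face of the C1–O bond, fixing C6 and the face at C5.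

Step 8
Reactants: 14 [(1S,2S,6S)-3-oxo-2-[(triethylsilyl)oxy]-7-oxabicyclo[4.1.0]hept-4-en-2-yl]methyl benzoate
Product: 15 [(1S,5R,6S)-5-(benzoyloxy)-6-hydroxy-2-oxo-1-[(triethylsilyl)oxy]cyclohex-3-en-1-yl]methyl benzoate
Conditions: PhCO2H (4 equiv), iPr2NEt (0.5 equiv), MeCN, 45 °C
Reagents that add atoms: benzoic acid, O=C(O)c1ccccc1
Why: Benzoate should open the vinylogously activated epoxide by SN2 attack at allylic C5 (C6 is neopentylic, next to quaternary C1) with inversion, giving the trans C5-benzoate/C6-alcohol with C6–OH cis to the C1 oxygen.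

Step 9
Reactants: 15 [(1S,5R,6S)-5-(benzoyloxy)-6-hydroxy-2-oxo-1-[(triethylsilyl)oxy]cyclohex-3-en-1-yl]methyl benzoate
Product: 16 zeylenone
Conditions: HF·pyridine, THF/pyridine, 0 °C to rt
Reagents that add atoms: none
Why: Fluoride-mediated desilylation should cleave the tertiary triethylsilyl ether under mildly acidic conditions that leave both benzoates, the enone and all three stereocentres untouched.

Compound list
1 | 2,2-dimethyl-1,3-dioxan-5-one | CC1(C)OCC(=O)CO1 | starting material
2 | vinylmagnesium bromide | C=C[Mg]Br | starting material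
3 | 5-ethenyl-2,2-dimethyl-1,3-dioxan-5-ol | CC1(C)OCC(O)(C=C)CO1 | intermediate
4 | 2-ethenylpropane-1,2,3-triol | OCC(O)(CO)C=C | intermediate
5 | (2S)-2-hydroxy-2-(hydroxymethyl)but-3-en-1-yl benzoate | O=C(OC[C@@](C=C)(O)CO)c1ccccc1 | intermediate
6 | (2R)-2-[(benzoyloxy)methyl]-2-hydroxybut-3-enoic acid | O=C(OC[C@@](C=C)(O)C(=O)O)c1ccccc1 | intermediate
7 | triethylsilyl (2R)-2-[(benzoyloxy)methyl]-2-[(triethylsilyl)oxy]but-3-enoate | O=C(OC[C@@](C=C)(O[Si](CC)(CC)CC)C(=O)O[Si](CC)(CC)CC)c1ccccc1 | intermediate
8 | (2R)-2-(chlorocarbonyl)-2-[(triethylsilyl)oxy]but-3-en-1-yl benzoate | O=C(OC[C@@](C=C)(O[Si](CC)(CC)CC)C(=O)Cl)c1ccccc1 | intermediate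
9 | (2S)-3-chloro-2-formyl-3-oxo-2-[(triethylsilyl)oxy]propyl benzoate | O=C(OC[C@@](C=O)(O[Si](CC)(CC)CC)C(=O)Cl)c1ccccc1 | intermediate
10 | allyltriphenylphosphonium bromide | C=CC[P+](c1ccccc1)(c1ccccc1)c1ccccc1.[Br-] | starting material
11 | allylidenetriphenylphosphorane | C=CC=P(c1ccccc1)(c1ccccc1)c1ccccc1 | intermediate
12 | (2S,4Z)-2-formyl-3-oxo-2-[(triethylsilyl)oxy]-6-(triphenyl-λ5-phosphanylidene)hex-4-en-1-yl benzoate | O=C(OC[C@@](C=O)(O[Si](CC)(CC)CC)C(=O)/C=C\C=P(c1ccccc1)(c1ccccc1)c1ccccc1)c1ccccc1 | intermediate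
13 | [(1R)-2-oxo-1-[(triethylsilyl)oxy]cyclohexa-3,5-dien-1-yl]methyl benzoate | O=C(OC[C@@]1(O[Si](CC)(CC)CC)C(=O)C=CC=C1)c1ccccc1 | intermediate
14 | [(1S,2S,6S)-3-oxo-2-[(triethylsilyl)oxy]-7-oxabicyclo[4.1.0]hept-4-en-2-yl]methyl benzoate | O=C(OC[C@@]1(O[Si](CC)(CC)CC)C(=O)C=C[C@@H]2O[C@@H]21)c1ccccc1 | intermediate
15 | [(1S,5R,6S)-5-(benzoyloxy)-6-hydroxy-2-oxo-1-[(triethylsilyl)oxy]cyclohex-3-en-1-yl]methyl benzoate | O=C(OC[C@@]1(O[Si](CC)(CC)CC)C(=O)C=C[C@@H](OC(=O)c2ccccc2)[C@@H]1O)c1ccccc1 | intermediate
16 | zeylenone, [(1S,5R,6S)-5-(benzoyloxy)-1,6-dihydroxy-2-oxocyclohex-3-en-1-yl]methyl benzoate | O=C(OC[C@@]1(O)C(=O)C=C[C@@H](OC(=O)c2ccccc2)[C@@H]1O)c1ccccc1 | target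

Total step count: 9. Longest linear sequence: 9 steps (1 to 16); the phosphonium salt 10 is bought.

Steps most likely to fail:

Step 6 (Proposed new method). The unacylated ylide may olefinate the free aldehyde before γ-acylation, or the vinylogous ylide may oligomerise instead of reaching the cisoid geometry needed for ring closure. The fallback uses known chemistry and sets out from 8. Fe(acac)3-catalysed acylation of but-3-enylmagnesium bromide (THF, −78 °C) should give the dienyl ketone (2R)-2-ethenyl-3-oxo-2-[(triethylsilyl)oxy]hept-6-en-1-yl benzoate F1. Ring-closing metathesis with second-generation Grubbs catalyst (CH2Cl2, 40 °C) should then close C5=C6 to the cyclohexenone [(1R)-2-oxo-1-[(triethylsilyl)oxy]cyclohex-5-en-1-yl]methyl benzoate F2. Dehydrogenation with 2-iodoxybenzoic acid (DMSO, 70 °C) can only introduce C3=C4, because C1 is quaternary, and returns to the route at 13.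

Step 7. Facial selectivity of the epoxidation may be poor, with attack anti to the silyloxy group or at the α,β-alkene. The fallback sets out from 13 and relies on hydroxyl direction instead of sterics. HF·pyridine at −20 °C should give the free ortho-quinol [(1R)-1-hydroxy-2-oxocyclohexa-3,5-dien-1-yl]methyl benzoate F3, used at once in dilute solution before Diels–Alder dimerisation. VO(acac)2/tBuOOH (CH2Cl2, 0 °C) should deliver oxygen syn to the tertiary allylic hydroxyl, giving the epoxy alcohol [(1S,2S,6S)-2-hydroxy-3-oxo-7-oxabicyclo[4.1.0]hept-4-en-2-yl]methyl benzoate F4. Ti(OiPr)4-mediated opening with PhCO2H at the carbon remote from the carbinol (C5) then comes back to the route at 16.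

Step 2. Enantioselectivity may be insufficient for the vinyl-substituted triol, or may erode by benzoyl migration between the two hydroxymethyl arms. The fallback sets out from 4 and replaces catalysis by classical resolution. Unselective monobenzoylation (BzCl, pyridine, CH2Cl2, −40 °C) should give the racemic monobenzoate rac-2-hydroxy-2-(hydroxymethyl)but-3-en-1-yl benzoate F5. The same TEMPO/chlorite oxidation gives the racemic acid rac-2-[(benzoyloxy)methyl]-2-hydroxybut-3-enoic acid F6. Crystallisation with 1-phenylethylamine (whichever enantiomer crystallises the (R)-acid better) should furnish the diastereomerically pure salt 1-phenylethylammonium (2R)-2-[(benzoyloxy)methyl]-2-hydroxybut-3-enoate F7. Acidification returns to the route at 6.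

Further compounds
F1 | step 6 | (2R)-2-ethenyl-3-oxo-2-[(triethylsilyl)oxy]hept-6-en-1-yl benzoate | O=C(OC[C@@](C=C)(O[Si](CC)(CC)CC)C(=O)CCC=C)c1ccccc1
F2 | step 6 | [(1R)-2-oxo-1-[(triethylsilyl)oxy]cyclohex-5-en-1-yl]methyl benzoate | O=C(OC[C@@]1(O[Si](CC)(CC)CC)C(=O)CCC=C1)c1ccccc1
F3 | step 7 | [(1R)-1-hydroxy-2-oxocyclohexa-3,5-dien-1-yl]methyl benzoate | O=C(OC[C@@]1(O)C(=O)C=CC=C1)c1ccccc1
F4 | step 7 | [(1S,2S,6S)-2-hydroxy-3-oxo-7-oxabicyclo[4.1.0]hept-4-en-2-yl]methyl benzoate | O=C(OC[C@@]1(O)C(=O)C=C[C@@H]2O[C@@H]21)c1ccccc1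
F5 | step 2 | rac-2-hydroxy-2-(hydroxymethyl)but-3-en-1-yl benzoate | O=C(OCC(C=C)(O)CO)c1ccccc1
F6 | step 2 | rac-2-[(benzoyloxy)methyl]-2-hydroxybut-3-enoic acid | O=C(OCC(C=C)(O)C(=O)O)c1ccccc1
F7 | step 2 | 1-phenylethylammonium (2R)-2-[(benzoyloxy)methyl]-2-hydroxybut-3-enoate (amine drawn without its configuration) | O=C(OC[C@@](C=C)(O)C(=O)[O-])c1ccccc1.CC([NH3+])c1ccccc1
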